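The constants were chosen freely; no experiment stands behind them.

I am the chemist running J with G over a trace of L at the temperatures below, and I want to know which flask holds the most J.G at the end.

| setting | north | south-east | east | north-east |
|---|---|---|---|---|
| J | 0.10 M | 0.10 M | 0.10 M | 0.10 M |
| G | 1.20 equiv | 1.20 equiv | 1.20 equiv | 1.20 equiv |
| L | 0.059 mol% | 0.059 mol% | 0.059 mol% | 0.059 mol% |
| temperature | 90 °C | 70 °C | 110 °C | 130 °C |
| time | 20 h | 20 h | 20 h | 20 h |

    G + L → G.L (k1 = 0.73 M⁻¹ h⁻¹, Ea1 = 85.0 kJ mol⁻¹)
    J + G + L ⇌ J.G + L, rate k2*[J]*[G]*[L] forward; the back reaction follows from the equilibrium constant (K2 = 15 M⁻¹, k2 = 16000 M⁻² h⁻¹, Ea2 = 47.0 kJ mol⁻¹, ΔH2 = −20.0 kJ mol⁻¹)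
    G → X (k3 = 0.76 h⁻¹, Ea3 = 118 kJ mol⁻¹)
    (constants at 90 °C)

- all constants are for 90 °C and move with temperature by the activation energies and enthalpies

* the flask that comes out highest in amount of J.G, in percent of the J charged, or "all alike" when all lie within 1.5 percentage points (north / south-east / east / north-east / all alike)
* J.G at the end, in percent of the J charged, north
* J.G at the end, in percent of the J charged, south-east
* J.G at the end, in percent of the J charged, east
* J.G at the end, in percent of the J charged, north-east

My own reckoning runs north in slow motion, holding [J] and [L] at their charges.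

1. First instants. [L] is 5.90 × 10⁻⁵ M, so G couples with a pseudo-first-order constant of 0.0944 h⁻¹. G goes to X with 0.76 h⁻¹, faster than it couples. I drop the capture of G by L, because its constant on G, 4.31 × 10⁻⁵ h⁻¹, is far below the loss to X.

2. Middle. G decays with 0.854 h⁻¹, the sum of the two. J.G climbs toward the coupling share of the G charged, 13.3% of the J charged.

3. End. [G] is now low, yet L still runs the back reaction, with a constant of forward constant times [L] over the equilibrium constant. Each released G either couples again or goes to X, and 89.0% of them go to X. The product of the back constant and that share is what I call the drain constant, the first-order rate at which J.G is lost once G is low: 0.0560 h⁻¹.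

4. Rise and drain together give two consecutive first-order stages, so north ends at 4.33%.

5. South-east: coupling 0.0381 h⁻¹, loss to X 0.0779 h⁻¹, drain 0.0116 h⁻¹. That gives 27.4%.

6. East: coupling 0.213 h⁻¹, loss to X 5.84 h⁻¹, drain 0.193 h⁻¹. That gives 0.0881%.

7. North-east: coupling 0.442 h⁻¹, loss to X 36.7 h⁻¹, drain 0.562 h⁻¹. That gives <0.001%.

8. My pick is south-east.

The forecast names south-east, with 5.2% north, 25% south-east, 0.12% east and 0% north-east. Its grounds include that “the catalyst keeps running the reverse step and the released G is lost to X”. Its south-east figure is lower than mine, and its north figure is higher than mine.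

The simulation gives 4.56% north, 24.7% south-east, 0.109% east and 0% north-east, so south-east stands highest.

In north, J.G falls from 7.57% after 10.0 h to 4.56% after 20.0 h, with G at 0.271% of its charge, which reads as a loss of 0.0507 h⁻¹ against a drain constant of 0.0560 h⁻¹. In east, J.G falls from 0.670% after 10.0 h to 0.109% after 20.0 h, with G at 0.0179% of its charge at the earlier time, which reads as a loss of 0.182 h⁻¹ against a drain constant of 0.193 h⁻¹.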